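The β-hydroxy ketone is disconnected at its aldol bond, and the remaining 6-acetyl-2H-chromene across the pyran ring at C4–C4a and O1–C2. The key step is a formal [3+3] annulation: prenal and 2,4-dihydroxy-6-methoxyacetophenone, a simple arene with no pyran ring, combine by Knoevenagel-type C-alkylation and oxa-6π electrocyclization to form both pyran bonds in one operation. It exploits the hydrogen bond between the C5 hydroxyl and the C6 ketone of the benzene ring: with that hydroxyl chelated, only the para oxygen (future O1) is free and the carbon between the two oxygens (future C4a) is the nucleophile. A catalytic enantioselective Mukaiyama aldol with benzaldehyde then sets the carbinol stereocenter.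

Key step: step 1

Remark: for the SiCl4/bisphosphoramide aldol the (R,R)-Lewis base is taken to deliver enol silanes to the Re face of aromatic aldehydes, so the (S,S)-enantiomer is specified for the (S)-carbinol, which needs Si-face attack; ring atoms carry chromene numbers (O1, C2 to C8a) except where compound 1 is numbered from its acetyl-bearing carbon.

Step 1
Reactants: 1 1-(2,4-dihydroxy-6-methoxyphenyl)ethan-1-one; 2 3-methylbut-2-enal (prenal)
Product: 4 1-(5-hydroxy-7-methoxy-2,2-dimethyl-2H-chromen-6-yl)ethan-1-one, via ortho-quinone methide 3 (not isolated)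
Conditions: 2 (2 equiv), ethylenediammonium diacetate (20 mol%), xylene, 140 °C
Reagents that add atoms: none
Why: The diammonium acetate turns 2 into an α,β-unsaturated iminium ion, which is attacked at its iminium carbon by ring carbon C3 of 1 (the CH between the two hydroxyls, acting as the enol carbon of the free para hydroxyl), and loss of the amine gives 1-oxatriene 3, which closes thermally so that C4–C4a and then O1–C2 of the pyran ring are made in the same flask. The closest known reaction type is the amine-catalysed formal [3+3] annulation of resorcinols and acylphloroglucinols with enals (Knoevenagel condensation followed by oxa-6π electrocyclization). The pyran ring closes in a pericyclic, disrotatory 6π mode over O=C–C=CH–CH=CMe2 of 3, not by an ionic 6-endo addition, and the return of aromaticity should make the closure irreversible in practice. No stereocenter is formed, since C2 carries two methyl groups. The step needs C–C bond formation at C3 instead of C5 and closure through the para oxygen instead of the ortho oxygen; the ortho hydroxyl of 1 is locked in a hydrogen bond to the acetyl C=O, which leaves the para hydroxyl as the only free and the more acidic oxygen and should direct the electrophile, as is usual for monochelated resorcinol ketones, to the less hindered carbon flanked by the two hydroxyls. A second annulation cannot follow because the remaining hydroxyl of 4 has no free ortho carbon.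

Step 2
Reactants: 4 1-(5-hydroxy-7-methoxy-2,2-dimethyl-2H-chromen-6-yl)ethan-1-one
Product: 5 [(7-methoxy-2,2-dimethyl-6-{1-[(trimethylsilyl)oxy]ethenyl}-2H-chromen-5-yl)oxy](trimethyl)silane
Conditions: TMSOTf (2.4 equiv), Et3N (3 equiv), CH2Cl2, 0 °C to rt; pentane trituration and filtration, no aqueous work-up
Reagents that add atoms: trimethylsilyl trifluoromethanesulfonate (TMSOTf), C[Si](C)(C)OS(=O)(=O)C(F)(F)F
Why: Soft enolisation and O-silylation with TMSOTf and Et3N (silyl enol ether formation) should convert the only enolisable position, the acetyl CH3, into the terminal enol silane and at the same time cap the chelated phenol, whose proton would otherwise consume SiCl4 in step 3.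

Step 3
Reactants: 5 [(7-methoxy-2,2-dimethyl-6-{1-[(trimethylsilyl)oxy]ethenyl}-2H-chromen-5-yl)oxy](trimethyl)silane; 6 benzaldehyde
Product: 8 (3S)-3-hydroxy-1-(5-hydroxy-7-methoxy-2,2-dimethyl-2H-chromen-6-yl)-3-phenylpropan-1-one (target), via trichlorosilyl aldolate 7 (not isolated)
Conditions: 6 (1.2 equiv), SiCl4 (1.5 equiv), (S,S)-N,N'-bis[3,5-dimethyl-4-oxido-3,5-dihydro-4H-dinaphtho[2,1-d:1',2'-f][1,3,2]diazaphosphepin-4-yl]-N,N'-dimethylpentane-1,5-diamine (5 mol%), i-Pr2NEt (10 mol%), CH2Cl2, −78 °C; sat. aq NaHCO3; citric acid, MeOH, 0 °C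
Reagents that add atoms: none
Why: Lewis-base-activated Mukaiyama aldol addition: the chiral phosphoramide-bound trichlorosilyl cation binds 6 and the unsubstituted enol silane carbon of 5 should add through an open transition state to the Si face left exposed by the (S,S)-ligand, which sets the (S)-carbinol as the chelated trichlorosilyl aldolate 7 (protected against retro-aldol and dehydration) before mild hydrolysis frees the secondary and the phenolic hydroxyl.

Compound list
1 | 1-(2,4-dihydroxy-6-methoxyphenyl)ethan-1-one | COc1cc(O)cc(O)c1C(C)=O | starting material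
2 | 3-methylbut-2-enal (prenal) | CC(C)=CC=O | starting material
3 | (2Z)-4-acetyl-3-hydroxy-5-methoxy-2-(3-methylbut-2-en-1-ylidene)cyclohexa-3,5-dien-1-one (ortho-quinone methide) | O=C1C=C(OC)C(C(C)=O)=C(O)/C1=C/C=C(C)C | intermediate
4 | 1-(5-hydroxy-7-methoxy-2,2-dimethyl-2H-chromen-6-yl)ethan-1-one | COc1cc2c(c(O)c1C(C)=O)C=CC(C)(C)O2 | intermediate
5 | [(7-methoxy-2,2-dimethyl-6-{1-[(trimethylsilyl)oxy]ethenyl}-2H-chromen-5-yl)oxy](trimethyl)silane | COc1cc2c(c(O[Si](C)(C)C)c1C(=C)O[Si](C)(C)C)C=CC(C)(C)O2 | intermediate
6 | benzaldehyde | O=Cc1ccccc1 | starting material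
7 | (3S)-1-{7-methoxy-2,2-dimethyl-5-[(trimethylsilyl)oxy]-2H-chromen-6-yl}-3-phenyl-3-[(trichlorosilyl)oxy]propan-1-one | COc1cc2c(c(O[Si](C)(C)C)c1C(=O)C[C@H](O[Si](Cl)(Cl)Cl)c1ccccc1)C=CC(C)(C)O2 | intermediate
8 | (3S)-3-hydroxy-1-(5-hydroxy-7-methoxy-2,2-dimethyl-2H-chromen-6-yl)-3-phenylpropan-1-one | COc1cc2c(c(O)c1C(=O)C[C@H](O)c1ccccc1)C=CC(C)(C)O2 | target

Total step count: 3. Longest linear sequence: 3 steps (1 to 4 to 5 to 8).

Steps most likely to fail, most risky first:

Step 3. The twisted, doubly ortho-substituted enol silane may add slowly, so that protodesilylation by adventitious HCl outruns the aldol addition, or facial discrimination may erode. The fallback sets the stereocenter on an alkene instead of on the aldehyde; it sets out from 4 and comes back at 8. The phenol of 4 is capped with MOMCl and NaH in DMF to give MOM ether F1. Claisen–Schmidt condensation of F1 with 6 (KOH, EtOH) gives chalcone F2. Juliá–Colonna epoxidation with poly-D-leucine, urea–H2O2 and DBU in THF, a nucleophilic oxidant that should touch only the electron-poor enone and not the chromene alkene, gives (2S,3R)-epoxy ketone F3, the mirror image of the (2R,3S) series obtained with poly-L-leucine. Reductive cleavage of the Cα–O bond with Na[PhSeB(OEt)3] (from PhSeSePh and NaBH4 in EtOH) and AcOH leaves the benzylic C–O bond untouched and gives MOM-protected aldol F4. ZnBr2 and n-PrSH in CH2Cl2 at 0 °C then remove the MOM group to give 8.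

Step 1. C–C bond formation may leak to C5, between the free hydroxyl and the methoxyl, or the ring may close through the chelated oxygen, so that regioisomeric chromenes form. The fallback takes the regiochemical question out of the annulation by symmetry and settles it afterwards by a chelation-controlled ether cleavage; it sets out from 2 and comes back at 4. Prenal 2 is condensed under the same amine catalysis with the commercial symmetric phenol F5, whose two ortho carbons are equivalent, to give the single dimethoxy chromene F6. BCl3 (1.1 equiv, CH2Cl2, −78 °C) should then cleave the 5-methoxyl, which is flanked on both sides, twisted out of conjugation and hence the more Lewis-basic of the two ethers ortho to the ketone, to give 4.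

Step 2. The hydrogen-bonded phenol may silylate incompletely, or the aryl and enol trimethylsilyl ethers may hydrolyse during isolation and return 4. The fallback carries the phenol as a robust silyl ether that is removed only at the end; it sets out from 4 and comes back at 8. TBSOTf and 2,6-lutidine in CH2Cl2 give TBS ether F7. LiN(i-Pr)2 followed by TMSCl in THF at −78 °C gives enol silane F8. The aldol addition of step 3 with 6 gives TBS-protected aldol F9, and Bu4NF buffered with AcOH in THF at 0 °C cleaves the aryl silyl ether to give 8.

Further compounds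
F1 | step 3 | 1-[7-methoxy-5-(methoxymethoxy)-2,2-dimethyl-2H-chromen-6-yl]ethan-1-one | COc1cc2c(c(OCOC)c1C(C)=O)C=CC(C)(C)O2
F2 | step 3 | (2E)-1-[7-methoxy-5-(methoxymethoxy)-2,2-dimethyl-2H-chromen-6-yl]-3-phenylprop-2-en-1-one | COc1cc2c(c(OCOC)c1C(=O)/C=C/c1ccccc1)C=CC(C)(C)O2
F3 | step 3 | [7-methoxy-5-(methoxymethoxy)-2,2-dimethyl-2H-chromen-6-yl][(2S,3R)-3-phenyloxiran-2-yl]methanone | COc1cc2c(c(OCOC)c1C(=O)[C@H]1O[C@@H]1c1ccccc1)C=CC(C)(C)O2
F4 | step 3 | (3S)-3-hydroxy-1-[7-methoxy-5-(methoxymethoxy)-2,2-dimethyl-2H-chromen-6-yl]-3-phenylpropan-1-one | COc1cc2c(c(OCOC)c1C(=O)C[C@H](O)c1ccccc1)C=CC(C)(C)O2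
F5 | step 1 | 1-(4-hydroxy-2,6-dimethoxyphenyl)ethan-1-one | COc1cc(O)cc(OC)c1C(C)=O
F6 | step 1 | 1-(5,7-dimethoxy-2,2-dimethyl-2H-chromen-6-yl)ethan-1-one | COc1cc2c(c(OC)c1C(C)=O)C=CC(C)(C)O2
F7 | step 2 | 1-{5-[(tert-butyldimethylsilyl)oxy]-7-methoxy-2,2-dimethyl-2H-chromen-6-yl}ethan-1-one | COc1cc2c(c(O[Si](C)(C)C(C)(C)C)c1C(C)=O)C=CC(C)(C)O2
F8 | step 2 | tert-butyl[(7-methoxy-2,2-dimethyl-6-{1-[(trimethylsilyl)oxy]ethenyl}-2H-chromen-5-yl)oxy]dimethylsilane | COc1cc2c(c(O[Si](C)(C)C(C)(C)C)c1C(=C)O[Si](C)(C)C)C=CC(C)(C)O2
F9 | step 2 | (3S)-1-{5-[(tert-butyldimethylsilyl)oxy]-7-methoxy-2,2-dimethyl-2H-chromen-6-yl}-3-hydroxy-3-phenylpropan-1-one | COc1cc2c(c(O[Si](C)(C)C(C)(C)C)c1C(=O)C[C@H](O)c1ccccc1)C=CC(C)(C)O2
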